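**Retrosynthetic overview**

- The depside ester bond (ring A C4–O to the ring B carbonyl) is cut last. It is formed from a ring A phenol with a free 4-OH and a MOM-protected ring B acid chloride; methylation of the ring A 2-OH and MOM removal follow the coupling.
- The route rests on ring A: C1 carries CO2Me, C2 and C4 carry oxygen, C3, C5 and C6 carry CH3. The meta oxygens and three methyls of this fully substituted orsellinate are those of a cyclohexane-1,3-dione with the methyls on sp3 carbons.
- That dione is made by a Michael–Claisen annulation of methyl 3-oxopentanoate with methyl tiglate (C1–C6, then C3–C4) and is dehydrogenated afterwards.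
- Ring B is bought aromatic as methyl atrarate and adjusted by C5 chlorination, 4-O-MOM protection, 2-O-methylation and saponification.
- Ring A is the only ring formed (step 1, aromatised in step 2).

Key step: step 1

Remark on the chemistry: locants in both rings follow orsellinate numbering (C1 bears the carboxyl carbon, C2 and C4 the oxygens; primes mark ring B). Dione 4 is written as the triketo tautomer; it should exist largely as enols and as a diastereomer mixture, which has no consequence.

**Route**

Step 1
Reactants: 1 methyl 3-oxopentanoate; 2 methyl tiglate (methyl (E)-2-methylbut-2-enoate)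
Product: 4 methyl 3,5,6-trimethyl-2,4-dioxocyclohexane-1-carboxylate (diastereomer mixture), via Michael adduct 3 (not isolated)
Conditions: NaOMe (1.2 equiv), MeOH (concentrated), reflux, 48 h; then 2 M HCl, 0 °C
Reagents that add atoms: none
Why: Methoxide deprotonates 1 at the carbon between its two carbonyls, and this enolate adds in a Michael reaction to the β-carbon of 2 (ring bond C1–C6) to give 3; after proton transfer the ethyl-ketone enolate attacks the tiglate-derived ester carbonyl through its methylene carbon and expels methoxide (ring bond C3–C4), a Claisen condensation of the Dieckmann type. The closest known reaction is the Michael–Claisen annulation of acetoacetates or 3-oxopentanoates with crotonates, which gives dihydroresorcylates. The ring closes in the favoured 6-(enolendo)-exo-trig mode, and every other enolate/ester pairing in 3 would give a four-membered ring. The four sp3 centres C1, C3, C5 and C6 are formed without control (C1 and C3 equilibrate through the enols), which is accepted because all four become sp2 in step 2. The step needs C-alkylation at the doubly activated carbon, secured because NaOMe deprotonates only that carbon to a useful extent; it must also overcome the low electrophilicity of the α,β-disubstituted acceptor, and here the essentially irreversible deprotonation of the 2-alkyl-1,3-dione product at C3 drains the reversible addition, helped by high concentration and long reflux.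

Step 2
Reactants: 4 methyl 3,5,6-trimethyl-2,4-dioxocyclohexane-1-carboxylate
Product: 5 methyl 2,4-dihydroxy-3,5,6-trimethylbenzoate
Conditions: DDQ (1.1 equiv), 1,4-dioxane, reflux
Reagents that add atoms: none
Why: DDQ should abstract hydride from C6 of the dienol form of 4 (giving an oxygen-stabilised cation) and loss of the C5 proton aromatises the ring, a quinone dehydrogenation of a cyclohexane-1,3-dione to a resorcinol that is driven by aromatisation and removes all four stereocentres.

Step 3
Reactants: 6 methyl atrarate (methyl 2,4-dihydroxy-3,6-dimethylbenzoate)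
Product: 7 methyl 5-chloro-2,4-dihydroxy-3,6-dimethylbenzoate
Conditions: SO2Cl2 (1.05 equiv), Et2O, 0 °C to rt
Reagents that add atoms: sulfuryl chloride, O=S(=O)(Cl)Cl
Why: Electrophilic aromatic chlorination; C5 is the only unsubstituted ring carbon of 6 and is activated ortho to the 4-OH and para to the 2-OH, so one equivalent should chlorinate there alone.

Step 4
Reactants: 7 methyl 5-chloro-2,4-dihydroxy-3,6-dimethylbenzoate
Product: 8 methyl 5-chloro-2-hydroxy-4-(methoxymethoxy)-3,6-dimethylbenzoate
Conditions: MOMCl (1.2 equiv), K2CO3, acetone, 0 °C to rt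
Reagents that add atoms: chloromethyl methyl ether, COCCl
Why: Williamson-type O-alkylation; the 4-OH (para to the ester, acidified by the ortho chlorine) is the one deprotonated by K2CO3, whereas the 2-OH is held in a hydrogen bond to the ester carbonyl and should stay free.

Step 5
Reactants: 8 methyl 5-chloro-2-hydroxy-4-(methoxymethoxy)-3,6-dimethylbenzoate
Product: 9 methyl 5-chloro-2-methoxy-4-(methoxymethoxy)-3,6-dimethylbenzoate
Conditions: MeI (3 equiv), K2CO3, DMF, 40 °C
Reagents that add atoms: iodomethane, CI
Why: Williamson etherification of the remaining chelated phenol, which needs the polar solvent and excess MeI; the MOM ether, aryl chloride and ester are inert to these conditions.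

Step 6
Reactants: 9 methyl 5-chloro-2-methoxy-4-(methoxymethoxy)-3,6-dimethylbenzoate
Product: 10 5-chloro-2-methoxy-4-(methoxymethoxy)-3,6-dimethylbenzoic acid
Conditions: KOH (10 equiv), DMSO/H2O, 90 °C; then 1 M HCl to pH 4, 0 °C
Reagents that add atoms: potassium hydroxide, [K+].[OH-]
Why: Saponification of a di-ortho-substituted benzoate, slow and therefore run with poorly solvated hydroxide in DMSO; the MOM ether is stable to base and should survive a brief, cold acidification to pH 4.

Step 7
Reactants: 10 5-chloro-2-methoxy-4-(methoxymethoxy)-3,6-dimethylbenzoic acid; 5 methyl 2,4-dihydroxy-3,5,6-trimethylbenzoate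
Product: 12 methyl 4-{[5-chloro-2-methoxy-4-(methoxymethoxy)-3,6-dimethylbenzoyl]oxy}-2-hydroxy-3,5,6-trimethylbenzoate, via acid chloride 11 (not isolated)
Conditions: 10 (1.1 equiv), 1-chloro-N,N,2-trimethylprop-1-en-1-amine (1.1 equiv), CH2Cl2, 0 °C to rt; then 5, NaH (1.05 equiv), THF, 0 to 45 °C
Reagents that add atoms: none
Why: Nucleophilic acyl substitution of an acid chloride by a phenoxide; the chloride is made under neutral conditions that spare the MOM ether, and one equivalent of NaH deprotonates the more acidic, non-chelated 4-OH of 5 (para to the ester), while the 2-OH stays locked in its hydrogen bond to the ester carbonyl.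

Step 8
Reactants: 12 methyl 4-{[5-chloro-2-methoxy-4-(methoxymethoxy)-3,6-dimethylbenzoyl]oxy}-2-hydroxy-3,5,6-trimethylbenzoate
Product: 13 methyl 4-{[5-chloro-2-methoxy-4-(methoxymethoxy)-3,6-dimethylbenzoyl]oxy}-2-methoxy-3,5,6-trimethylbenzoate
Conditions: MeI (3 equiv), K2CO3, DMF, 40 °C
Reagents that add atoms: iodomethane, CI
Why: Williamson methylation of the hydrogen-bonded 2-OH; the tetra-ortho-substituted aryl benzoate is shielded from carbonate and the MOM ether is base-stable.

Step 9
Reactants: 13 methyl 4-{[5-chloro-2-methoxy-4-(methoxymethoxy)-3,6-dimethylbenzoyl]oxy}-2-methoxy-3,5,6-trimethylbenzoate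
Product: 14 methyl 4-[(5-chloro-4-hydroxy-2-methoxy-3,6-dimethylbenzoyl)oxy]-2-methoxy-3,5,6-trimethylbenzoate (CNP0192286.0)
Conditions: HCl (4 M in 1,4-dioxane), MeOH/CH2Cl2, rt
Reagents that add atoms: none
Why: Acid-catalysed acetal exchange (MOM cleavage) passes the methylene to methanol and frees the 4'-OH, while the two hindered esters, the aryl methyl ethers and the aryl chloride should be untouched at room temperature.

**Compound list**

1 | methyl 3-oxopentanoate | CCC(=O)CC(=O)OC | starting material
2 | methyl tiglate, methyl (E)-2-methylbut-2-enoate | C/C=C(\C)C(=O)OC | starting material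
3 | dimethyl 2,3-dimethyl-4-propanoylpentanedioate (Michael adduct, diastereomer mixture, not isolated) | CCC(=O)C(C(=O)OC)C(C)C(C)C(=O)OC | intermediate
4 | methyl 3,5,6-trimethyl-2,4-dioxocyclohexane-1-carboxylate (diastereomer mixture) | COC(=O)C1C(C)C(C)C(=O)C(C)C1=O | intermediate
5 | methyl 2,4-dihydroxy-3,5,6-trimethylbenzoate | COC(=O)c1c(C)c(C)c(O)c(C)c1O | intermediate
6 | methyl atrarate, methyl 2,4-dihydroxy-3,6-dimethylbenzoate | COC(=O)c1c(C)cc(O)c(C)c1O | starting material
7 | methyl 5-chloro-2,4-dihydroxy-3,6-dimethylbenzoate | COC(=O)c1c(C)c(Cl)c(O)c(C)c1O | intermediate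
8 | methyl 5-chloro-2-hydroxy-4-(methoxymethoxy)-3,6-dimethylbenzoate | COCOc1c(Cl)c(C)c(C(=O)OC)c(O)c1C | intermediate
9 | methyl 5-chloro-2-methoxy-4-(methoxymethoxy)-3,6-dimethylbenzoate | COCOc1c(Cl)c(C)c(C(=O)OC)c(OC)c1C | intermediate
10 | 5-chloro-2-methoxy-4-(methoxymethoxy)-3,6-dimethylbenzoic acid | COCOc1c(Cl)c(C)c(C(=O)O)c(OC)c1C | intermediate
11 | 5-chloro-2-methoxy-4-(methoxymethoxy)-3,6-dimethylbenzoyl chloride (not isolated) | COCOc1c(Cl)c(C)c(C(=O)Cl)c(OC)c1C | intermediate
12 | methyl 4-{[5-chloro-2-methoxy-4-(methoxymethoxy)-3,6-dimethylbenzoyl]oxy}-2-hydroxy-3,5,6-trimethylbenzoate | COCOc1c(Cl)c(C)c(C(=O)Oc2c(C)c(C)c(C(=O)OC)c(O)c2C)c(OC)c1C | intermediate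
13 | methyl 4-{[5-chloro-2-methoxy-4-(methoxymethoxy)-3,6-dimethylbenzoyl]oxy}-2-methoxy-3,5,6-trimethylbenzoate | COCOc1c(Cl)c(C)c(C(=O)Oc2c(C)c(C)c(C(=O)OC)c(OC)c2C)c(OC)c1C | intermediate
14 | methyl 4-[(5-chloro-4-hydroxy-2-methoxy-3,6-dimethylbenzoyl)oxy]-2-methoxy-3,5,6-trimethylbenzoate | COC(=O)c1c(C)c(C)c(OC(=O)c2c(C)c(Cl)c(O)c(C)c2OC)c(C)c1OC | target

**Step count**

Total: 9 steps. Longest linear sequence: 7 steps (6 to 14, steps 3 to 9); the ring A branch is 5 steps (steps 1, 2, 7, 8, 9).

**Steps most likely to fail**

Step 1. Conjugate addition to the α,β-disubstituted enoate may be too slow and too reversible, so that retro-Claisen cleavage and self-condensation of the keto ester use up the donor before the ring closes. The fallback sets out from 2 and comes back at 4; it moves the ketone into the acceptor and uses a malonate donor, so the addition is to a much more electrophilic enone. Ester 2 is converted with MeNHOMe·HCl and iPrMgCl (THF, −20 °C) into (E)-N-methoxy-N,2-dimethylbut-2-enamide F1. EtMgBr then gives (E)-4-methylhex-4-en-3-one F2. Dimethyl malonate and NaOMe in refluxing MeOH should add to F2 to give dimethyl 2-(3-methyl-4-oxohexan-2-yl)propanedioate F3, which under the same conditions closes to 4 by attack of the ethyl-ketone enolate on a malonate ester (bond C2–C3).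

Step 7. Acyl transfer between a di-ortho-substituted acid chloride and a phenoxide flanked by two methyls may stall, which leaves time for hydrolysis of the chloride, loss of the MOM group or acylation at the 2-OH. The fallback sets out from 7 and comes back at 14; it replaces base-mediated acylation by acid-mediated esterification through a mixed trifluoroacetic anhydride, the usual answer to tetra-ortho-substituted aryl benzoates, and therefore uses an acid-stable benzyl ether in place of MOM. BnBr/K2CO3 in acetone should give methyl 4-(benzyloxy)-5-chloro-2-hydroxy-3,6-dimethylbenzoate F4. MeI/K2CO3 in DMF then gives methyl 4-(benzyloxy)-5-chloro-2-methoxy-3,6-dimethylbenzoate F5, and KOH in DMSO/H2O gives 4-(benzyloxy)-5-chloro-2-methoxy-3,6-dimethylbenzoic acid F6. With (CF3CO)2O in toluene at rt, F6 forms 4-(benzyloxy)-5-chloro-2-methoxy-3,6-dimethylbenzoic trifluoroacetic anhydride F7, which should acylate the unchelated 4-OH of 5 to give methyl 4-{[4-(benzyloxy)-5-chloro-2-methoxy-3,6-dimethylbenzoyl]oxy}-2-hydroxy-3,5,6-trimethylbenzoate F8. MeI/K2CO3 in DMF gives methyl 4-{[4-(benzyloxy)-5-chloro-2-methoxy-3,6-dimethylbenzoyl]oxy}-2-methoxy-3,5,6-trimethylbenzoate F9. Short hydrogenolysis (H2, 1 atm, 10% Pd/C, EtOAc, stopped at full conversion to spare the aryl chloride) then gives 14.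

Step 2. Over-oxidation is the concern: DDQ may go on to abstract hydride from the benzylic methyls of the electron-rich product, or add to the enol, before dehydrogenation is complete. The fallback sets out from 4 and comes back at 5; it replaces hydride abstraction by ionic halogenation and dehydrohalogenation. N-Chlorosuccinimide in CH2Cl2 at 0 °C should chlorinate the enolised dione at C3 to give methyl 3-chloro-3,5,6-trimethyl-2,4-dioxocyclohexane-1-carboxylate F10. Heating F10 in DMF with LiCl at 100 °C should expel HCl, through acid-mediated chlorine migration and elimination, to give 5 without touching the methyl groups.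

**Further compounds**

F1 | step 1 | (E)-N-methoxy-N,2-dimethylbut-2-enamide | C/C=C(\C)C(=O)N(C)OC
F2 | step 1 | (E)-4-methylhex-4-en-3-one | C/C=C(\C)C(=O)CC
F3 | step 1 | dimethyl 2-(3-methyl-4-oxohexan-2-yl)propanedioate (diastereomer mixture) | CCC(=O)C(C)C(C)C(C(=O)OC)C(=O)OC
F4 | step 7 | methyl 4-(benzyloxy)-5-chloro-2-hydroxy-3,6-dimethylbenzoate | COC(=O)c1c(C)c(Cl)c(OCc2ccccc2)c(C)c1O
F5 | step 7 | methyl 4-(benzyloxy)-5-chloro-2-methoxy-3,6-dimethylbenzoate | COC(=O)c1c(C)c(Cl)c(OCc2ccccc2)c(C)c1OC
F6 | step 7 | 4-(benzyloxy)-5-chloro-2-methoxy-3,6-dimethylbenzoic acid | OC(=O)c1c(C)c(Cl)c(OCc2ccccc2)c(C)c1OC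
F7 | step 7 | 4-(benzyloxy)-5-chloro-2-methoxy-3,6-dimethylbenzoic trifluoroacetic anhydride | O=C(OC(=O)C(F)(F)F)c1c(C)c(Cl)c(OCc2ccccc2)c(C)c1OC
F8 | step 7 | methyl 4-{[4-(benzyloxy)-5-chloro-2-methoxy-3,6-dimethylbenzoyl]oxy}-2-hydroxy-3,5,6-trimethylbenzoate | COC(=O)c1c(C)c(C)c(OC(=O)c2c(C)c(Cl)c(OCc3ccccc3)c(C)c2OC)c(C)c1O
F9 | step 7 | methyl 4-{[4-(benzyloxy)-5-chloro-2-methoxy-3,6-dimethylbenzoyl]oxy}-2-methoxy-3,5,6-trimethylbenzoate | COC(=O)c1c(C)c(C)c(OC(=O)c2c(C)c(Cl)c(OCc3ccccc3)c(C)c2OC)c(C)c1OC
F10 | step 2 | methyl 3-chloro-3,5,6-trimethyl-2,4-dioxocyclohexane-1-carboxylate (diastereomer mixture) | COC(=O)C1C(C)C(C)C(=O)C(C)(Cl)C1=O
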